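## Structural features

The target is a cembranolide (cembrane numbering throughout). It has a fourteen-membered carbocycle C1–C14, a cis-fused α-methylene-γ-butyrolactone on C1/C2 (C15, C16, exocyclic C17), and a 1,2-dioxane made by an O–O bridge between C8 and C11 (ring C8–C9–C10–C11–O–O). C3=C4 is E, and C12=C13 has C11 and C14 cis. The five stereocentres form two clusters: C1/C2 (1R,2R, cis fusion) and C7/C8/C11 (7R acetate beside the quaternary 8S peroxy carbon, 11R, with the C7 and C12 arms cis on the dioxane). C3–C6 and C12–C14 insulate the clusters, so each needs its own absolute control. Fragile elements are the O–O bond, the allylic C11–H on a peroxide carbon (base-induced Kornblum–DeLaMare cleavage), the allylic C2–O lactone bond, the Michael-acceptor methylene lactone and the contra-thermodynamic C12=C13 geometry. The real difficulty is to close the large ring with the peroxide in place and to put a Z-trisubstituted alkene next to C11. The key step uses the position of C7 between quaternary C8 and C6: a C7 methyl ketone enolises only towards C6, and the cis-dioxane holds the C7 and C12 arms on one face, so a C6 enolate and a C5 allylic bromide meet far from the lactone and the O–O bond. The structures of seco bromo ketone 37 and macrocyclic ketone 39 agree with the target at C1, C2, C8, C11 and both alkenes (the C2 descriptor reads S only because C15 is saturated) and are used unchanged. What is corrected is the chemistry around them: the lactone α-CH2 is about as acidic as the methyl ketone; an α-peroxy ketone with hydrogen at C11 is base-labile; a late allylic bromination would not be selective; and a photo-oxygenation adduct of an achiral diene is racemic.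

## Logic of the disconnections

**45 ⇒ 41 ⇒ 40 ⇒ 39.** The C15–C17 bond, the acetyl C–O bond at C7 and the C7–H bond are cut. The methylene lactone and the acetate cannot coexist with enolate chemistry at C6. This leaves 39 without a Michael acceptor and with one stereocentre fewer. The forward steps must deliver 7R next to a quaternary carbon and methylenate with a base that spares the acetate and C11–H.

**39 ⇒ 37.** The C5–C6 bond is cut. It is the only ring bond flanked by a one-sided enolisable ketone and an allylic carbon, and it is remote from both heterocycles. The gain is an open chain that already holds all four remaining stereocentres. The forward step needs C-alkylation, ring closure over oligomerisation, and no free base left for C11–H or the lactone.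

**37 ⇒ 36 ⇒ 34 ⇒ 33.** Only functional groups change: the C7 carbonyl comes from a silyl-protected (7R)-alcohol, and the C5–Br bond from a silyl-protected allylic alcohol. The ketone is therefore absent in the basic olefination and appears one step before the ring closure. The bromide is made from an oxygen placed early, not by a late unselective bromination. The demand is selective activation of the primary allylic hydroxyl over the hindered C7 hydroxyl.

**33 ⇒ 31 + 15.** The C12=C13 double bond is cut. An α-oxygenated methyl ketone and a non-stabilised ylide give the required geometry (C11 cis to C14), and the cut divides the molecule into its two stereochemical clusters. The demand is that ylide addition to the C12 carbonyl of 15 outruns proton abstraction at C11.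

**15 ⇒ 14 ⇒ 13 ⇒ 11 ⇒ 10.** The C12 carbonyl is traced to a terminal alkyne, the O–C11 bond to displacement of a propargylic mesylate, and the O–C8 bond to opening of an epoxide by hydrogen peroxide. Both C–O bonds form with inversion at defined centres, and the base-labile ketone appears only after the ring is closed. The demands are clean inversion at tertiary C8 and attack by the peroxy oxygen in preference to the C7 hydroxyl.

**10 ⇒ 9 ⇒ 8 ⇒ 7 ⇒ 4 + 5, and 4 ⇒ 3 ⇒ 1 + 2.** The epoxide oxygen, the C11–H bond, the C11–C12 bond and the C9–C10 bond are cut in turn. This reduces the dioxane half to two achiral commercial compounds and puts each stereocentre under catalyst control. The demands are face-selective epoxidation of the only electron-rich alkene and E-selective sigmatropic formation of C7=C8.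

**31 ⇒ 30 ⇒ 29 ⇒ 27 ⇒ 26 ⇒ 25 ⇒ 24.** The C13–P, C13–I and C13–O bonds, the C13–C14 bond (methylenation) and the acyl bonds at C14 are cut. The two-carbon arm on C1 is derived from the acyl carbon of an aldol adduct. This removes any hydroxyl four atoms from the lactone carbonyl, which would translactonise. The demand is non-basic handling of the epimerisable, β-acyloxy aldehyde 26.

**24 ⇒ 23 ⇒ 22 ⇒ 18 + 19, and 18 ⇒ 16 + 17.** The C5–O bond, the C1–C2 bond with the lactone C–O bond, and the N-acyl bond are cut. An anti-aldol reaction sets C1 and C2 together and leads to the cis-lactone, while allylic oxidation is done while only one alkene is present. The demand is anti selectivity with the correct enolate face.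

## Other disconnections considered

**Alternative 1:** The cut is C1–C2 at the hydrocarbon level. In the forward step a cembrene A synthase, an ionisation-initiated (class one) diterpene synthase, converts geranylgeranyl diphosphate A1 into cembrene A A2, closing the fourteen-membered ring and setting C1 in one enzymatic step. In its favour, no chemical ring closure comes close in step economy for the carbocycle, and on this point the alternative is better than the chosen plan. Against it, A2 has no oxygen and three nearly equivalent trisubstituted alkenes. The target needs oxygen at C2, C7, C8, C11 and C16 and a shift of the C11=C12 alkene to C12=C13 with Z geometry. No chemical reagent distinguishes these sites, so tailoring enzymes that are not available would be needed. Mechanistically, the alternative relies on enzyme-guided carbocation chemistry and the chosen plan on an enolate SN2 reaction. Structurally, the alternative builds the ring first and oxidises later, whereas the chosen plan brings every heteroatom in before ring closure. Overall the alternative is shorter to the ring but much longer, and less certain, to the target.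

**Alternative 2:** The cuts are O–C8 and O–C11, with a temporary C7–C12 bond. In the forward step, sensitised photo-oxygenation of 1,3-dimethylcyclohexa-1,3-diene A3 gives the bicyclic endoperoxide A4 by a [4+2] addition. That forms both C–O bonds and the cis relationship at once, and later cleavage of the C7=C12 alkene would release a C7 aldehyde and a C12 methyl ketone on the dioxane. In its favour, the dioxane core arises in about three steps, against eight to reach 13, so on step count it is better than the chosen plan. Against it, A3 is achiral, so A4 forms as a racemate and must be resolved. The two carbonyls must be told apart, and a methyl group must be added to the C7 aldehyde by an organometallic reagent while the base-labile α-peroxy C12 ketone is already present. The chosen plan sets C8 and C11 by catalyst-controlled steps and stereospecific inversions and has C7 differentiated from the start. On one point the two are equal: both pass through an α-peroxy methyl ketone for the Z-olefination and share that liability.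

**Alternative 3:** The cut is C4–C5. In the forward step the terminal C5=C6 alkene of the seco alkenyl iodide A5 is hydroborated and the alkylborane is coupled with the C4 alkenyl iodide under palladium catalysis to give macrocycle A6. In its favour, this sp3–sp2 ring closure is well established, needs no strong base and fixes the E geometry of C3=C4 from the iodide. It also keeps a C7 stereocentre set early and does not remake it after cyclisation. On these points it is equal or better than an enolate closure. Against it, the O–O bond cannot be present during hydroboration and coupling, so A6 carries an acetonide at C7/C8 and a silyl ether at C11, with the opposite spatial arrangement at all three centres. The dioxane must then be built on the macrocycle by inversions at C7, at tertiary C8 and at the allylic C11. That last displacement is the reaction the chosen plan avoids by closing the dioxane on a propargylic centre. In step economy the alternative saves the late reduction but adds at least six steps after ring closure, against three in the chosen plan.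

Key step: step 25

Remark: positions are given in cembrane numbering (C18 = methyl on C4, C19 = methyl on C8, C20 = methyl on C12) for all fragments, independently of the locants in the compound names.

## Steps

Step 1
Reactants: 1 3-methylbut-3-en-2-ol; 2 triethyl orthoacetate
Product: 3 ethyl (E)-4-methylhex-4-enoate
Conditions: EtCO2H (cat.), 140 °C, removal of EtOH
Reagents that add atoms: none
Why: Johnson–Claisen rearrangement; the mixed ketene acetal rearranges through a chair with the carbinol methyl equatorial, which should give the E alkene C7=C8 and the C9–C10 bond, and the racemic centre of 1 is destroyed.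

Step 2
Reactants: 3 ethyl (E)-4-methylhex-4-enoate
Product: 4 (E)-N-methoxy-N,4-dimethylhex-4-enamide
Conditions: MeNH(OMe)·HCl, i-PrMgCl, THF, −20 °C
Reagents that add atoms: N,O-dimethylhydroxylamine hydrochloride, CNOC.Cl
Why: Weinreb amide formation by aminolysis of the ester with the magnesium amide; it allows a single acylation in the next step.

Step 3
Reactants: 4 (E)-N-methoxy-N,4-dimethylhex-4-enamide; 5 ethynyltrimethylsilane
Product: 7 (E)-7-methyl-1-(trimethylsilyl)non-7-en-1-yn-3-one, via lithium (trimethylsilyl)acetylide 6 (not isolated)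
Conditions: 5, n-BuLi, THF, −78 °C; then 4, −78 → 0 °C
Reagents that add atoms: none
Why: Acylation of a lithium acetylide by a Weinreb amide; the chelated tetrahedral intermediate collapses only on work-up, so the ynone (C11 carbonyl, C12≡C20) should form without over-addition.

Step 4
Reactants: 7 (E)-7-methyl-1-(trimethylsilyl)non-7-en-1-yn-3-one
Product: 8 (3S,7E)-7-methyl-1-(trimethylsilyl)non-7-en-1-yn-3-ol
Conditions: RuCl[(S,S)-TsDPEN](p-cymene) (1 mol %), i-PrOH, 23 °C
Reagents that add atoms: none
Why: Noyori asymmetric transfer hydrogenation of an alkynyl ketone; with the alkyne as the π-substituent the (S,S)-catalyst should give the (S)-alcohol at C11, and the isolated alkene is not reduced.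

Step 5
Reactants: 8 (3S,7E)-7-methyl-1-(trimethylsilyl)non-7-en-1-yn-3-ol
Product: 9 (3S)-5-[(2R,3R)-2,3-dimethyloxiran-2-yl]-1-(trimethylsilyl)pent-1-yn-3-ol
Conditions: D-fructose-derived Shi ketone (0.3 equiv), KHSO5 (as 2KHSO5·KHSO4·K2SO4), K2CO3, MeCN/CH2(OMe)2/aqueous buffer, 0 °C
Reagents that add atoms: potassium peroxymonosulfate, [K+].[O-]S(=O)(=O)OO
Why: Shi epoxidation; the chiral dioxirane attacks the only electron-rich alkene through the spiro transition state that should give the (7R,8R)-epoxide, and the silyl alkyne is inert to the electrophilic oxidant.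

Step 6
Reactants: 9 (3S)-5-[(2R,3R)-2,3-dimethyloxiran-2-yl]-1-(trimethylsilyl)pent-1-yn-3-ol
Product: 10 (3S)-5-[(2R,3R)-2,3-dimethyloxiran-2-yl]-1-(trimethylsilyl)pent-1-yn-3-yl methanesulfonate
Conditions: MsCl, Et3N, CH2Cl2, −20 °C
Reagents that add atoms: methanesulfonyl chloride, CS(=O)(=O)Cl
Why: Sulfonylation of the secondary alcohol with retention at C11; a propargylic mesylate resists ionisation and should survive the acidic step that follows.

Step 7
Reactants: 10 (3S)-5-[(2R,3R)-2,3-dimethyloxiran-2-yl]-1-(trimethylsilyl)pent-1-yn-3-yl methanesulfonate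
Product: 11 (3S,6S,7R)-6-hydroperoxy-7-hydroxy-6-methyl-1-(trimethylsilyl)oct-1-yn-3-yl methanesulfonate
Conditions: H2O2 (anhydrous, in Et2O, excess), H3PMo12O40 (3 mol %), 23 °C
Reagents that add atoms: hydrogen peroxide, OO
Why: Acid-catalysed perhydrolysis of an epoxide; hydrogen peroxide opens the activated epoxide at the tertiary carbon C8 with inversion, which sets 8S and leaves the (7R)-hydroxyl.

Step 8
Reactants: 11 (3S,6S,7R)-6-hydroperoxy-7-hydroxy-6-methyl-1-(trimethylsilyl)oct-1-yn-3-yl methanesulfonate
Product: 13 (1R)-1-[(3S,6R)-6-ethynyl-3-methyl-1,2-dioxan-3-yl]ethan-1-ol, via C-silylated dioxane 12 (not isolated)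
Conditions: K2CO3, MeOH, 0 → 23 °C
Reagents that add atoms: none
Why: Intramolecular Williamson-type alkylation of a hydroperoxide; the peroxy anion, more acidic and more nucleophilic than the C7 hydroxyl, displaces the propargylic mesylate 6-exo-tet with inversion to give 11R and hence the cis-dioxane, and methanolic carbonate then removes the C-silyl group.

Step 9
Reactants: 13 (1R)-1-[(3S,6R)-6-ethynyl-3-methyl-1,2-dioxan-3-yl]ethan-1-ol
Product: 14 triethyl{(1R)-1-[(3S,6R)-6-ethynyl-3-methyl-1,2-dioxan-3-yl]ethoxy}silane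
Conditions: Et3SiOTf, 2,6-lutidine, CH2Cl2, −78 → 0 °C
Reagents that add atoms: triethylsilyl trifluoromethanesulfonate, CC[Si](CC)(CC)OS(=O)(=O)C(F)(F)F
Why: Silylation of a hindered secondary alcohol with a silyl triflate; it prevents an alkoxide beside the peroxide (Grob-type C7–C8 cleavage) and keeps C7 from competing as a ketone in the olefination.

Step 10
Reactants: 14 triethyl{(1R)-1-[(3S,6R)-6-ethynyl-3-methyl-1,2-dioxan-3-yl]ethoxy}silane
Product: 15 1-[(3R,6S)-6-methyl-6-[(1R)-1-(triethylsilyloxy)ethyl]-1,2-dioxan-3-yl]ethan-1-one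
Conditions: Ph3PAuNTf2 (2 mol %), H2O (5 equiv), 1,4-dioxane, 23–40 °C
Reagents that add atoms: water, O
Why: Gold-catalysed Markovnikov hydration of a terminal alkyne gives the methyl ketone (C12, C20) under neutral conditions, which is needed because C11–H of 15 lies between a peroxide oxygen and a carbonyl.

Step 11
Reactants: 16 (S)-4-benzyloxazolidin-2-one; 17 methyl 4-chloro-4-oxobutanoate
Product: 18 methyl 4-[(S)-4-benzyl-2-oxooxazolidin-3-yl]-4-oxobutanoate
Conditions: Et3N, DMAP (cat.), CH2Cl2, 0 → 23 °C
Reagents that add atoms: none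
Why: N-Acylation of the oxazolidinone by an acid chloride under nucleophilic catalysis.

Step 12
Reactants: 18 methyl 4-[(S)-4-benzyl-2-oxooxazolidin-3-yl]-4-oxobutanoate; 19 3-methylbut-2-enal
Product: 22 (S)-4-benzyl-3-[(2R,3R)-2-(2-methylprop-1-en-1-yl)-5-oxotetrahydrofuran-3-carbonyl]oxazolidin-2-one, via silyl aldol adduct 20 (not isolated), via hydroxy ester 21 (not isolated)
Conditions: MgCl2 (0.2 equiv), Et3N, Me3SiCl, EtOAc, 23 °C; then citric acid, MeOH, 0 °C; then PPTS (cat.), CH2Cl2, 23 °C
Reagents that add atoms: none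
Why: Evans magnesium-halide-catalysed anti-aldol reaction; soft enolisation occurs at the imide α-carbon, the chelated Z-enolate should be attacked on the face away from the benzyl group, and the anti adduct sets C1 and C2 so that the γ-hydroxy ester closes to the cis-lactone under mild acid.

Step 13
Reactants: 22 (S)-4-benzyl-3-[(2R,3R)-2-(2-methylprop-1-en-1-yl)-5-oxotetrahydrofuran-3-carbonyl]oxazolidin-2-one
Product: 23 (S)-4-benzyl-3-[(2R,3R)-2-[(E)-3-hydroxy-2-methylprop-1-en-1-yl]-5-oxotetrahydrofuran-3-carbonyl]oxazolidin-2-one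
Conditions: SeO2 (0.5 equiv), t-BuOOH, CH2Cl2, 0 → 23 °C
Reagents that add atoms: tert-butyl hydroperoxide, CC(C)(C)OO (terminal oxidant; the oxygen is delivered through catalytic selenium dioxide, O=[Se]=O)
Why: Selenium dioxide allylic oxidation (ene reaction then [2,3]-shift) is selective for the E-methyl group of a trisubstituted alkene and gives the E allylic alcohol (C5–OH) while this is the only alkene present.

Step 14
Reactants: 23 (S)-4-benzyl-3-[(2R,3R)-2-[(E)-3-hydroxy-2-methylprop-1-en-1-yl]-5-oxotetrahydrofuran-3-carbonyl]oxazolidin-2-one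
Product: 24 (S)-4-benzyl-3-[(2R,3R)-2-[(E)-3-(tert-butyldimethylsilyloxy)-2-methylprop-1-en-1-yl]-5-oxotetrahydrofuran-3-carbonyl]oxazolidin-2-one
Conditions: t-BuMe2SiCl, imidazole, DMF, 0 °C
Reagents that add atoms: tert-butyldimethylsilyl chloride, CC(C)(C)[Si](C)(C)Cl
Why: Silylation of the primary allylic alcohol; the ether carries the C5 oxygen to the end of the route.

Step 15
Reactants: 24 (S)-4-benzyl-3-[(2R,3R)-2-[(E)-3-(tert-butyldimethylsilyloxy)-2-methylprop-1-en-1-yl]-5-oxotetrahydrofuran-3-carbonyl]oxazolidin-2-one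
Product: 25 S-ethyl (2R,3R)-2-[(E)-3-(tert-butyldimethylsilyloxy)-2-methylprop-1-en-1-yl]-5-oxotetrahydrofuran-3-carbothioate
Conditions: EtSH, n-BuLi, THF, 0 °C
Reagents that add atoms: ethanethiol, CCS
Why: Thiolate cleavage of the N-acyl oxazolidinone gives the thioester and returns the auxiliary; the weakly basic thiolate should not cause β-elimination of the lactone oxygen or epimerise C1.

Step 16
Reactants: 25 S-ethyl (2R,3R)-2-[(E)-3-(tert-butyldimethylsilyloxy)-2-methylprop-1-en-1-yl]-5-oxotetrahydrofuran-3-carbothioate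
Product: 26 (2R,3R)-2-[(E)-3-(tert-butyldimethylsilyloxy)-2-methylprop-1-en-1-yl]-5-oxotetrahydrofuran-3-carbaldehyde
Conditions: Et3SiH, Pd/C (10 wt %), acetone, 23 °C
Reagents that add atoms: none
Why: Fukuyama reduction of a thioester to the aldehyde under neutral conditions; the aldehyde is used at once because C1 is epimerisable.

Step 17
Reactants: 26 (2R,3R)-2-[(E)-3-(tert-butyldimethylsilyloxy)-2-methylprop-1-en-1-yl]-5-oxotetrahydrofuran-3-carbaldehyde
Product: 27 (4S,5S)-5-[(E)-3-(tert-butyldimethylsilyloxy)-2-methylprop-1-en-1-yl]-4-vinyldihydrofuran-2(3H)-one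
Conditions: Zn, CH2I2, Ti(Oi-Pr)4, THF, 23 °C
Reagents that add atoms: diiodomethane, ICI
Why: Takai-type methylenation with a zinc/titanium carbenoid is non-basic and aldehyde-selective, so C1 should not epimerise and the lactone oxygen should not be eliminated; it adds C13.

Step 18
Reactants: 27 (4S,5S)-5-[(E)-3-(tert-butyldimethylsilyloxy)-2-methylprop-1-en-1-yl]-4-vinyldihydrofuran-2(3H)-one
Product: 29 (4R,5S)-5-[(E)-3-(tert-butyldimethylsilyloxy)-2-methylprop-1-en-1-yl]-4-(2-hydroxyethyl)dihydrofuran-2(3H)-one, via B-alkyl borane 28 (not isolated)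
Conditions: 9-BBN, THF, 0 → 23 °C; then H2O2, NaHCO3 (aq), 0 °C
Reagents that add atoms: hydrogen peroxide, OO
Why: Hydroboration–oxidation; 9-BBN adds to the monosubstituted alkene in preference to the trisubstituted one and places boron, then oxygen, on C13, five atoms from the lactone carbonyl so that translactonisation is not favoured.

Step 19
Reactants: 29 (4R,5S)-5-[(E)-3-(tert-butyldimethylsilyloxy)-2-methylprop-1-en-1-yl]-4-(2-hydroxyethyl)dihydrofuran-2(3H)-one
Product: 30 (4S,5S)-5-[(E)-3-(tert-butyldimethylsilyloxy)-2-methylprop-1-en-1-yl]-4-(2-iodoethyl)dihydrofuran-2(3H)-one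
Conditions: I2, PPh3, imidazole, CH2Cl2, 0 °C
Reagents that add atoms: iodine, II
Why: Appel-type iodination of the primary alcohol through its alkoxyphosphonium salt.

Step 20
Reactants: 30 (4S,5S)-5-[(E)-3-(tert-butyldimethylsilyloxy)-2-methylprop-1-en-1-yl]-4-(2-iodoethyl)dihydrofuran-2(3H)-one
Product: 31 {2-[(2S,3S)-2-[(E)-3-(tert-butyldimethylsilyloxy)-2-methylprop-1-en-1-yl]-5-oxotetrahydrofuran-3-yl]ethyl}triphenylphosphonium iodide
Conditions: PPh3, MeCN, 80 °C
Reagents that add atoms: triphenylphosphine, c1ccc(cc1)P(c1ccccc1)c1ccccc1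
Why: SN2 quaternisation of triphenylphosphine by the primary iodide.

Step 21
Reactants: 31 {2-[(2S,3S)-2-[(E)-3-(tert-butyldimethylsilyloxy)-2-methylprop-1-en-1-yl]-5-oxotetrahydrofuran-3-yl]ethyl}triphenylphosphonium iodide; 15 1-[(3R,6S)-6-methyl-6-[(1R)-1-(triethylsilyloxy)ethyl]-1,2-dioxan-3-yl]ethan-1-one
Product: 33 (4R,5S)-5-[(E)-3-(tert-butyldimethylsilyloxy)-2-methylprop-1-en-1-yl]-4-[(Z)-3-[(3R,6S)-6-methyl-6-[(1R)-1-(triethylsilyloxy)ethyl]-1,2-dioxan-3-yl]but-2-en-1-yl]dihydrofuran-2(3H)-one, via phosphorus ylide 32 (not isolated)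
Conditions: 31, KN(SiMe3)2 (0.95 equiv), THF, −78 °C; then 15, −78 → −20 °C
Reagents that add atoms: none
Why: Wittig olefination of an α-oxygenated methyl ketone with a non-stabilised ylide; such ketones give the trisubstituted alkene with the oxygen-bearing carbon and the new chain cis (C11 cis to C14), and the deficit of base means that only the ylide, which adds to the carbonyl faster than it abstracts C11–H, meets 15.

Step 22
Reactants: 33 (4R,5S)-5-[(E)-3-(tert-butyldimethylsilyloxy)-2-methylprop-1-en-1-yl]-4-[(Z)-3-[(3R,6S)-6-methyl-6-[(1R)-1-(triethylsilyloxy)ethyl]-1,2-dioxan-3-yl]but-2-en-1-yl]dihydrofuran-2(3H)-one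
Product: 34 (4R,5S)-4-[(Z)-3-[(3R,6S)-6-[(1R)-1-hydroxyethyl]-6-methyl-1,2-dioxan-3-yl]but-2-en-1-yl]-5-[(E)-3-hydroxy-2-methylprop-1-en-1-yl]dihydrofuran-2(3H)-one
Conditions: HF·pyridine, pyridine, THF, 0 → 23 °C
Reagents that add atoms: none
Why: Fluoride cleavage of both silyl ethers under buffered, non-basic conditions that leave the peroxide and the lactone untouched.

Step 23
Reactants: 34 (4R,5S)-4-[(Z)-3-[(3R,6S)-6-[(1R)-1-hydroxyethyl]-6-methyl-1,2-dioxan-3-yl]but-2-en-1-yl]-5-[(E)-3-hydroxy-2-methylprop-1-en-1-yl]dihydrofuran-2(3H)-one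
Product: 36 (4R,5S)-5-[(E)-3-bromo-2-methylprop-1-en-1-yl]-4-[(Z)-3-[(3R,6S)-6-[(1R)-1-hydroxyethyl]-6-methyl-1,2-dioxan-3-yl]but-2-en-1-yl]dihydrofuran-2(3H)-one, via allylic mesylate 35 (not isolated)
Conditions: MsCl (1.05 equiv), Et3N, CH2Cl2, −40 °C; then LiBr, THF, 0 °C
Reagents that add atoms: lithium bromide, [Li+].[Br-]
Why: Selective sulfonylation of the primary allylic alcohol and Finkelstein-type SN2 displacement by bromide; the C7 hydroxyl next to the quaternary carbon is too hindered to react at this temperature.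

Step 24
Reactants: 36 (4R,5S)-5-[(E)-3-bromo-2-methylprop-1-en-1-yl]-4-[(Z)-3-[(3R,6S)-6-[(1R)-1-hydroxyethyl]-6-methyl-1,2-dioxan-3-yl]but-2-en-1-yl]dihydrofuran-2(3H)-one
Product: 37 (4R,5S)-4-[(Z)-3-[(3R,6S)-6-acetyl-6-methyl-1,2-dioxan-3-yl]but-2-en-1-yl]-5-[(E)-3-bromo-2-methylprop-1-en-1-yl]dihydrofuran-2(3H)-one (seco bromo ketone)
Conditions: Dess–Martin periodinane, NaHCO3, CH2Cl2, 0 → 23 °C
Reagents that add atoms: none
Why: Dess–Martin oxidation of the secondary alcohol to the C7 methyl ketone under buffered conditions that spare the allylic bromide and the peroxide; the ketone is unveiled only at this point.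

Step 25
Reactants: 37 (4R,5S)-4-[(Z)-3-[(3R,6S)-6-acetyl-6-methyl-1,2-dioxan-3-yl]but-2-en-1-yl]-5-[(E)-3-bromo-2-methylprop-1-en-1-yl]dihydrofuran-2(3H)-one
Product: 39 (1R,2S,3E,8S,11R,12Z)-8,11-epidioxy-7-oxo-17-norcembra-3,12-dien-16,2-olide (macrocyclic ketone), via potassium enolate 38 (not isolated)
Conditions: KN(SiMe3)2 (1.05 equiv), THF (2 mM), −78 °C; then −78 → −10 °C
Reagents that add atoms: none
Why: KN(SiMe3)2 removes a proton from the C6 methyl group, the only enolisable position of the C7 ketone because C8 is quaternary, and the enolate carbon displaces the primary allylic bromide at C5 by SN2, forming C5–C6. The closest known reaction type is the intramolecular alkylation of a stabilised carbanion by an allylic halide used to close fourteen-membered carbocycles, here with a ketone enolate. The ring closes in a 14-exo-tet mode and no stereocentre is created. The cis-dioxane holds the C7 and C12 arms on one face, the two alkenes and the lactone remove rotors, and the 2 mM concentration disfavours oligomers. C- over O-alkylation is expected from the soft allylic bromide in THF. The base is consumed at −78 °C by the most accessible and inductively acidified methyl ketone, so no free amide base remains for C11–H (Kornblum–DeLaMare cleavage) or, to a damaging extent, for the comparably acidic lactone α-hydrogens; a lactone enolate formed by proton transfer cannot reach C5, since that would require a trans-cyclohexene. The enolate cannot expel the peroxide because the O–O bond sits on C8, the α′-carbon, which bears no hydrogen.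

Step 26
Reactants: 39 (1R,2S,3E,8S,11R,12Z)-8,11-epidioxy-7-oxo-17-norcembra-3,12-dien-16,2-olide
Product: 40 (1R,2S,3E,7R,8S,11R,12Z)-8,11-epidioxy-7-hydroxy-17-norcembra-3,12-dien-16,2-olide
Conditions: (S)-2-methyl-CBS-oxazaborolidine, catecholborane, toluene, −78 °C
Reagents that add atoms: none
Why: Corey–Bakshi–Shibata reduction; the quaternary C8 flank is the large and C6H2 the small substituent, so the (S)-catalyst should deliver hydride to give the (7R)-alcohol (the sense that a chelate of the carbonyl and the C8 peroxy oxygen would also give, and opposite to the polar Felkin–Anh sense), and catecholborane does not touch the alkenes or the lactone at this temperature.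

Step 27
Reactants: 40 (1R,2S,3E,7R,8S,11R,12Z)-8,11-epidioxy-7-hydroxy-17-norcembra-3,12-dien-16,2-olide
Product: 41 (1R,2S,3E,7R,8S,11R,12Z)-7-acetoxy-8,11-epidioxy-17-norcembra-3,12-dien-16,2-olide
Conditions: Ac2O, pyridine, DMAP (cat.), CH2Cl2, 23 °C
Reagents that add atoms: acetic anhydride, CC(=O)OC(C)=O
Why: Acylation of the secondary alcohol; the ester also protects the C7 oxygen from forming an alkoxide next to the peroxide in the last step.

Step 28
Reactants: 41 (1R,2S,3E,7R,8S,11R,12Z)-7-acetoxy-8,11-epidioxy-17-norcembra-3,12-dien-16,2-olide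
Product: 45 (1R,2R,3E,7R,8S,11R,12Z)-7-acetoxy-8,11-epidioxycembra-3,12,15(17)-trien-16,2-olide (target), via lithium enolate 42 (not isolated), via Mannich base 43 (not isolated), via ammonium iodide 44 (not isolated)
Conditions: LiN(SiMe3)2 (1.1 equiv), THF, −78 °C; CH2=NMe2+ I−, −78 → 0 °C; then MeI, MeOH, 23 °C; then NaHCO3 (aq)/CH2Cl2
Reagents that add atoms: N,N-dimethylmethyleneiminium iodide, C=[N+](C)C.[I-]
Why: Mannich reaction of the lactone enolate with Eschenmoser's salt, then quaternisation and Hofmann-type elimination; LiN(SiMe3)2 deprotonates the lactone but is too weak a base for the acetate, and the exocyclic alkene creates no stereocentre.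

## Compound list

1 | 3-methylbut-3-en-2-ol (racemic) | CC(O)C(C)=C | starting material
2 | triethyl orthoacetate | CCOC(C)(OCC)OCC | starting material
3 | ethyl (E)-4-methylhex-4-enoate | CCOC(=O)CC/C(C)=C/C | intermediate
4 | (E)-N-methoxy-N,4-dimethylhex-4-enamide | CON(C)C(=O)CC/C(C)=C/C | intermediate
5 | ethynyltrimethylsilane | C#C[Si](C)(C)C | starting material
6 | lithium (trimethylsilyl)acetylide | [Li]C#C[Si](C)(C)C | intermediate (not isolated)
7 | (E)-7-methyl-1-(trimethylsilyl)non-7-en-1-yn-3-one | C/C=C(\C)CCC(=O)C#C[Si](C)(C)C | intermediate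
8 | (3S,7E)-7-methyl-1-(trimethylsilyl)non-7-en-1-yn-3-ol | C/C=C(\C)CC[C@H](O)C#C[Si](C)(C)C | intermediate
9 | (3S)-5-[(2R,3R)-2,3-dimethyloxiran-2-yl]-1-(trimethylsilyl)pent-1-yn-3-ol | C[C@H]1O[C@]1(C)CC[C@H](O)C#C[Si](C)(C)C | intermediate
10 | (3S)-5-[(2R,3R)-2,3-dimethyloxiran-2-yl]-1-(trimethylsilyl)pent-1-yn-3-yl methanesulfonate | C[C@H]1O[C@]1(C)CC[C@H](OS(C)(=O)=O)C#C[Si](C)(C)C | intermediate
11 | (3S,6S,7R)-6-hydroperoxy-7-hydroxy-6-methyl-1-(trimethylsilyl)oct-1-yn-3-yl methanesulfonate | C[C@@H](O)[C@@](C)(OO)CC[C@H](OS(C)(=O)=O)C#C[Si](C)(C)C | intermediate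
12 | (1R)-1-[(3S,6R)-3-methyl-6-[(trimethylsilyl)ethynyl]-1,2-dioxan-3-yl]ethan-1-ol | C[C@@H](O)[C@]1(C)CC[C@@H](OO1)C#C[Si](C)(C)C | intermediate (not isolated)
13 | (1R)-1-[(3S,6R)-6-ethynyl-3-methyl-1,2-dioxan-3-yl]ethan-1-ol | C[C@@H](O)[C@]1(C)CC[C@@H](OO1)C#C | intermediate
14 | triethyl{(1R)-1-[(3S,6R)-6-ethynyl-3-methyl-1,2-dioxan-3-yl]ethoxy}silane | CC[Si](CC)(CC)O[C@H](C)[C@]1(C)CC[C@@H](OO1)C#C | intermediate
15 | 1-[(3R,6S)-6-methyl-6-[(1R)-1-(triethylsilyloxy)ethyl]-1,2-dioxan-3-yl]ethan-1-one | CC[Si](CC)(CC)O[C@H](C)[C@]1(C)CC[C@@H](OO1)C(C)=O | intermediate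
16 | (S)-4-benzyloxazolidin-2-one | O=C1OC[C@H](Cc2ccccc2)N1 | starting material
17 | methyl 4-chloro-4-oxobutanoate | COC(=O)CCC(Cl)=O | starting material
18 | methyl 4-[(S)-4-benzyl-2-oxooxazolidin-3-yl]-4-oxobutanoate | COC(=O)CCC(=O)N1[C@@H](Cc2ccccc2)COC1=O | intermediate
19 | 3-methylbut-2-enal | CC(C)=CC=O | starting material
20 | methyl (3R,4R)-3-[(S)-4-benzyl-2-oxooxazolidine-3-carbonyl]-6-methyl-4-(trimethylsilyloxy)hept-5-enoate | COC(=O)C[C@@H](C(=O)N1[C@@H](Cc2ccccc2)COC1=O)[C@H](O[Si](C)(C)C)C=C(C)C | intermediate (not isolated)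
21 | methyl (3R,4R)-3-[(S)-4-benzyl-2-oxooxazolidine-3-carbonyl]-4-hydroxy-6-methylhept-5-enoate | COC(=O)C[C@@H](C(=O)N1[C@@H](Cc2ccccc2)COC1=O)[C@H](O)C=C(C)C | intermediate (not isolated)
22 | (S)-4-benzyl-3-[(2R,3R)-2-(2-methylprop-1-en-1-yl)-5-oxotetrahydrofuran-3-carbonyl]oxazolidin-2-one | O=C1O[C@H](C=C(C)C)[C@H](C(=O)N2[C@@H](Cc3ccccc3)COC2=O)C1 | intermediate
23 | (S)-4-benzyl-3-[(2R,3R)-2-[(E)-3-hydroxy-2-methylprop-1-en-1-yl]-5-oxotetrahydrofuran-3-carbonyl]oxazolidin-2-one | O=C1O[C@H](/C=C(\C)CO)[C@H](C(=O)N2[C@@H](Cc3ccccc3)COC2=O)C1 | intermediate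
24 | (S)-4-benzyl-3-[(2R,3R)-2-[(E)-3-(tert-butyldimethylsilyloxy)-2-methylprop-1-en-1-yl]-5-oxotetrahydrofuran-3-carbonyl]oxazolidin-2-one | O=C1O[C@H](/C=C(\C)CO[Si](C)(C)C(C)(C)C)[C@H](C(=O)N2[C@@H](Cc3ccccc3)COC2=O)C1 | intermediate
25 | S-ethyl (2R,3R)-2-[(E)-3-(tert-butyldimethylsilyloxy)-2-methylprop-1-en-1-yl]-5-oxotetrahydrofuran-3-carbothioate | O=C1O[C@H](/C=C(\C)CO[Si](C)(C)C(C)(C)C)[C@H](C(=O)SCC)C1 | intermediate
26 | (2R,3R)-2-[(E)-3-(tert-butyldimethylsilyloxy)-2-methylprop-1-en-1-yl]-5-oxotetrahydrofuran-3-carbaldehyde | O=C1O[C@H](/C=C(\C)CO[Si](C)(C)C(C)(C)C)[C@H](C=O)C1 | intermediate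
27 | (4S,5S)-5-[(E)-3-(tert-butyldimethylsilyloxy)-2-methylprop-1-en-1-yl]-4-vinyldihydrofuran-2(3H)-one | O=C1O[C@H](/C=C(\C)CO[Si](C)(C)C(C)(C)C)[C@H](C=C)C1 | intermediate
28 | (4R,5S)-4-[2-(9-borabicyclo[3.3.1]nonan-9-yl)ethyl]-5-[(E)-3-(tert-butyldimethylsilyloxy)-2-methylprop-1-en-1-yl]dihydrofuran-2(3H)-one | O=C1O[C@H](/C=C(\C)CO[Si](C)(C)C(C)(C)C)[C@H](CCB2C3CCCC2CCC3)C1 | intermediate (not isolated)
29 | (4R,5S)-5-[(E)-3-(tert-butyldimethylsilyloxy)-2-methylprop-1-en-1-yl]-4-(2-hydroxyethyl)dihydrofuran-2(3H)-one | O=C1O[C@H](/C=C(\C)CO[Si](C)(C)C(C)(C)C)[C@H](CCO)C1 | intermediate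
30 | (4S,5S)-5-[(E)-3-(tert-butyldimethylsilyloxy)-2-methylprop-1-en-1-yl]-4-(2-iodoethyl)dihydrofuran-2(3H)-one | O=C1O[C@H](/C=C(\C)CO[Si](C)(C)C(C)(C)C)[C@H](CCI)C1 | intermediate
31 | {2-[(2S,3S)-2-[(E)-3-(tert-butyldimethylsilyloxy)-2-methylprop-1-en-1-yl]-5-oxotetrahydrofuran-3-yl]ethyl}triphenylphosphonium iodide | O=C1O[C@H](/C=C(\C)CO[Si](C)(C)C(C)(C)C)[C@H](CC[P+](c2ccccc2)(c2ccccc2)c2ccccc2)C1.[I-] | intermediate
32 | ylide of 31 (C13=PPh3; lactone 2S,3S as in 31) | O=C1O[C@H](/C=C(\C)CO[Si](C)(C)C(C)(C)C)[C@H](CC=P(c2ccccc2)(c2ccccc2)c2ccccc2)C1 | intermediate (not isolated)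
33 | (4R,5S)-5-[(E)-3-(tert-butyldimethylsilyloxy)-2-methylprop-1-en-1-yl]-4-[(Z)-3-[(3R,6S)-6-methyl-6-[(1R)-1-(triethylsilyloxy)ethyl]-1,2-dioxan-3-yl]but-2-en-1-yl]dihydrofuran-2(3H)-one | CC[Si](CC)(CC)O[C@H](C)[C@]1(C)CC[C@@H](OO1)/C(C)=C\C[C@@H]2CC(=O)O[C@@H]2/C=C(\C)CO[Si](C)(C)C(C)(C)C | intermediate
34 | (4R,5S)-4-[(Z)-3-[(3R,6S)-6-[(1R)-1-hydroxyethyl]-6-methyl-1,2-dioxan-3-yl]but-2-en-1-yl]-5-[(E)-3-hydroxy-2-methylprop-1-en-1-yl]dihydrofuran-2(3H)-one | C[C@@H](O)[C@]1(C)CC[C@@H](OO1)/C(C)=C\C[C@@H]2CC(=O)O[C@@H]2/C=C(\C)CO | intermediate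
35 | (E)-3-[(2S,3R)-3-[(Z)-3-[(3R,6S)-6-[(1R)-1-hydroxyethyl]-6-methyl-1,2-dioxan-3-yl]but-2-en-1-yl]-5-oxotetrahydrofuran-2-yl]-2-methylallyl methanesulfonate | C[C@@H](O)[C@]1(C)CC[C@@H](OO1)/C(C)=C\C[C@@H]2CC(=O)O[C@@H]2/C=C(\C)COS(C)(=O)=O | intermediate (not isolated)
36 | (4R,5S)-5-[(E)-3-bromo-2-methylprop-1-en-1-yl]-4-[(Z)-3-[(3R,6S)-6-[(1R)-1-hydroxyethyl]-6-methyl-1,2-dioxan-3-yl]but-2-en-1-yl]dihydrofuran-2(3H)-one | C[C@@H](O)[C@]1(C)CC[C@@H](OO1)/C(C)=C\C[C@@H]2CC(=O)O[C@@H]2/C=C(\C)CBr | intermediate
37 | (4R,5S)-4-[(Z)-3-[(3R,6S)-6-acetyl-6-methyl-1,2-dioxan-3-yl]but-2-en-1-yl]-5-[(E)-3-bromo-2-methylprop-1-en-1-yl]dihydrofuran-2(3H)-one (seco bromo ketone) | CC(=O)[C@]1(C)CC[C@@H](OO1)/C(C)=C\C[C@@H]2CC(=O)O[C@@H]2/C=C(\C)CBr | intermediate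
38 | potassium enolate of 37 (C6=C7–O−) | [K+].[O-]C(=C)[C@]1(C)CC[C@@H](OO1)/C(C)=C\C[C@@H]2CC(=O)O[C@@H]2/C=C(\C)CBr | intermediate (not isolated)
39 | (1R,2S,3E,8S,11R,12Z)-8,11-epidioxy-7-oxo-17-norcembra-3,12-dien-16,2-olide (macrocyclic ketone) | C1C(=O)O[C@@H]2/C=C(\C)CCC(=O)[C@]3(C)CC[C@@H](OO3)/C(C)=C\C[C@H]12 | intermediate
40 | (1R,2S,3E,7R,8S,11R,12Z)-8,11-epidioxy-7-hydroxy-17-norcembra-3,12-dien-16,2-olide | C1C(=O)O[C@@H]2/C=C(\C)CC[C@@H](O)[C@]3(C)CC[C@@H](OO3)/C(C)=C\C[C@H]12 | intermediate
41 | (1R,2S,3E,7R,8S,11R,12Z)-7-acetoxy-8,11-epidioxy-17-norcembra-3,12-dien-16,2-olide | C1C(=O)O[C@@H]2/C=C(\C)CC[C@@H](OC(C)=O)[C@]3(C)CC[C@@H](OO3)/C(C)=C\C[C@H]12 | intermediate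
42 | lithium enolate of 41 (C15=C16–O−) | [Li+].C1=C([O-])O[C@@H]2/C=C(\C)CC[C@@H](OC(C)=O)[C@]3(C)CC[C@@H](OO3)/C(C)=C\C[C@H]12 | intermediate (not isolated)
43 | 15-(dimethylaminomethyl) derivative of 41 (Mannich base, C15 epimers) | CN(C)CC1C(=O)O[C@@H]2/C=C(\C)CC[C@@H](OC(C)=O)[C@]3(C)CC[C@@H](OO3)/C(C)=C\C[C@H]12 | intermediate (not isolated)
44 | 15-(trimethylammoniomethyl) derivative of 41, iodide | C[N+](C)(C)CC1C(=O)O[C@@H]2/C=C(\C)CC[C@@H](OC(C)=O)[C@]3(C)CC[C@@H](OO3)/C(C)=C\C[C@H]12.[I-] | intermediate (not isolated)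
45 | (1R,2R,3E,7R,8S,11R,12Z)-7-acetoxy-8,11-epidioxycembra-3,12,15(17)-trien-16,2-olide | C=C1C(=O)O[C@@H]2/C=C(\C)CC[C@@H](OC(C)=O)[C@]3(C)CC[C@@H](OO3)/C(C)=C\C[C@H]12 | target

## Step count and least certain steps

Total step count: 28 (steps 1–10 dioxane half, steps 11–20 lactone half, steps 21–28 union and completion). Longest linear sequence: 18 steps (from 16/17 through steps 11–28, or equally from 1/2 through steps 1–10 and 21–28).

**Step 25 (key step).** The most likely failures are O-alkylation or oligomerisation instead of ring closure, and proton transfer that leaves base free to open the dioxane at C11–H. Fallback: starting from 37, the ketone is converted with Me3SiOTf and i-Pr2NEt at −78 °C into the trimethylsilyl enol ether F1. F1 is added slowly to Bu4N[Ph3SiF2] in THF at high dilution, so that the enolate is released by fluoride without any amide base and alkylates C5. The fallback returns to the route at 39.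

**Step 21.** The most likely failure is proton abstraction at C11 of 15 by the ylide, which collapses the O–O bond, in competition with carbonyl addition; erosion of the Z selectivity is the second risk. Fallback, which avoids any carbonyl at C12: starting from 26 and 14, aldehyde 26 is reduced (NaBH4, MeOH, −40 °C) to the hydroxymethyl lactone F2 and converted at once (I2, PPh3, imidazole) into the iodomethyl lactone F3. F3 is coupled with the terminal alkyne 14 in a copper/palladium-catalysed alkyl Sonogashira reaction ([Pd(allyl)Cl]2, N-heterocyclic carbene ligand, CuI, Cs2CO3) to give the internal alkyne F4. Palladium-catalysed syn-hydrostannation (Bu3SnH, Pd(PPh3)2Cl2) is expected to place tin on C12, next to the oxygen-bearing carbon, giving the alkenylstannane F5. Iodine gives the alkenyl iodide F6 with retention, and Negishi methylation (MeZnCl, Pd(PPh3)4) installs C20 with retention. The fallback returns to the route at 33.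

**Step 7.** The most likely failure is partial loss of configuration at the tertiary carbon C8 through a carbocation-like opening, or rearrangement of the activated epoxide. Fallback, which reverses the roles of the two oxygen-bearing carbons: starting from 10, hydrogen peroxide and KOH in MeOH displace the propargylic mesylate with inversion and remove the C-silyl group, giving the hydroperoxy epoxide F7. Catalytic camphorsulfonic acid in CH2Cl2 then lets the tethered hydroperoxide open the epoxide at C8 in a 6-exo mode with inversion. The fallback returns to the route at 13.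

**Step 26.** The most likely failure is poor facial selectivity, because the macrocycle's conformational preference (and the polar Felkin–Anh preference) may oppose the catalyst. Fallback: biocatalytic reduction of 39 with a panel of ketoreductases and NADPH recycling (glucose/glucose dehydrogenase, pH 7 buffer with co-solvent), choosing an R-selective enzyme. This makes no compound outside the list (F0) and returns at 40.

**Step 28.** The most likely failures are base-induced opening of the dioxane at C11–H and acyl transfer from the C7 acetate to the lactone enolate. Fallback, which takes the ester out of the enolate step: starting from 40, silylation (Et3SiOTf, 2,6-lutidine) gives the C7 triethylsilyl ether F8. Enolate formation (LiN(i-Pr)2, −78 °C), Eschenmoser's salt, MeI and NaHCO3 give the silylated methylene lactone F9. HF·pyridine gives the 7-hydroxy methylene lactone F10, and acetylation (Ac2O, pyridine, DMAP) returns to the route at 45.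

## Further compounds

F1 | step 25 | trimethylsilyl enol ether of 37 (C6=C7–OSiMe3) | C=C(O[Si](C)(C)C)[C@]1(C)CC[C@@H](OO1)/C(C)=C\C[C@@H]2CC(=O)O[C@@H]2/C=C(\C)CBr
F2 | step 21 | (4S,5R)-5-[(E)-3-(tert-butyldimethylsilyloxy)-2-methylprop-1-en-1-yl]-4-(hydroxymethyl)dihydrofuran-2(3H)-one | O=C1O[C@H](/C=C(\C)CO[Si](C)(C)C(C)(C)C)[C@H](CO)C1
F3 | step 21 | (4R,5R)-5-[(E)-3-(tert-butyldimethylsilyloxy)-2-methylprop-1-en-1-yl]-4-(iodomethyl)dihydrofuran-2(3H)-one | O=C1O[C@H](/C=C(\C)CO[Si](C)(C)C(C)(C)C)[C@H](CI)C1
F4 | step 21 | C12≡C13 alkyne analogue of 33 (no C20 methyl; other centres as in 33) | CC[Si](CC)(CC)O[C@H](C)[C@]1(C)CC[C@@H](OO1)C#CC[C@@H]2CC(=O)O[C@@H]2/C=C(\C)CO[Si](C)(C)C(C)(C)C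
F5 | step 21 | 12-(tributylstannyl) analogue of 33 (tin in place of C20; C11 cis to C14) | CC[Si](CC)(CC)O[C@H](C)[C@]1(C)CC[C@@H](OO1)/C([Sn](CCCC)(CCCC)CCCC)=C\C[C@@H]2CC(=O)O[C@@H]2/C=C(\C)CO[Si](C)(C)C(C)(C)C
F6 | step 21 | 12-iodo analogue of 33 (iodine in place of C20; C11 cis to C14) | CC[Si](CC)(CC)O[C@H](C)[C@]1(C)CC[C@@H](OO1)/C(I)=C\C[C@@H]2CC(=O)O[C@@H]2/C=C(\C)CO[Si](C)(C)C(C)(C)C
F7 | step 7 | (2R,3R)-2-[(3R)-3-hydroperoxypent-4-yn-1-yl]-2,3-dimethyloxirane | C[C@H]1O[C@]1(C)CC[C@@H](OO)C#C
F0 | step 26 | none | none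
F8 | step 28 | 7-O-triethylsilyl ether of 40 | C1C(=O)O[C@@H]2/C=C(\C)CC[C@@H](O[Si](CC)(CC)CC)[C@]3(C)CC[C@@H](OO3)/C(C)=C\C[C@H]12
F9 | step 28 | 7-O-triethylsilyl ether of 7-deacetyl-45 | C=C1C(=O)O[C@@H]2/C=C(\C)CC[C@@H](O[Si](CC)(CC)CC)[C@]3(C)CC[C@@H](OO3)/C(C)=C\C[C@H]12
F10 | step 28 | 7-deacetyl-45 (7R-hydroxy methylene lactone) | C=C1C(=O)O[C@@H]2/C=C(\C)CC[C@@H](O)[C@]3(C)CC[C@@H](OO3)/C(C)=C\C[C@H]12
A1 | alternative 1 | geranylgeranyl diphosphate | CC(C)=CCC/C(C)=C/CC/C(C)=C/CC/C(C)=C/COP(=O)(O)OP(=O)(O)O
A2 | alternative 1 | cembrene A | C=C(C)[C@@H]1C/C=C(\C)CC/C=C(\C)CC/C=C(\C)CC1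
A3 | alternative 2 | 1,3-dimethylcyclohexa-1,3-diene | CC1=CC(C)=CCC1
A4 | alternative 2 | 1,5-dimethyl-2,3-dioxabicyclo[2.2.2]oct-5-ene (enantiomer matching C8 and C11) | C[C@@]12CC[C@@H](OO1)C(C)=C2
A5 | alternative 3 | seco alkenyl iodide (C4 iodide, terminal C5=C6 alkene, C7/C8 acetonide, C11 silyl ether) | C=C[C@@H]1OC(C)(C)O[C@]1(C)CC[C@H](O[Si](C)(C)C(C)(C)C)/C(C)=C\C[C@@H]2CC(=O)O[C@@H]2/C=C(\C)I
A6 | alternative 3 | macrocyclic lactone with C7/C8 acetonide and C11 silyl ether | C1C(=O)O[C@@H]2/C=C(\C)CC[C@@H]3OC(C)(C)O[C@]3(C)CC[C@H](O[Si](C)(C)C(C)(C)C)/C(C)=C\C[C@H]12
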